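A direct plan would build ring A from cyclohexane-1,3-dione A1: C-prenylation in aqueous base to A2, then O-allylation to the vinylogous ester A3.
The lithium dienolate of A3 would be acylated by the tris-TBS Weinreb amide A4, made from (R)-danshensu 7, to give the β-diketone A5.
DDQ would dehydrogenate A5 to the aryl ketone A6; deallylation and desilylation would follow.
Weakest would be the DDQ dehydrogenation, run on the most advanced material: DDQ also cyclises ortho-prenylphenols such as A6 to chromenes and attacks electron-rich benzylic positions.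
Second would be the dienolate acylation: it would need two equivalents of enolate and C6-over-C4 and C-over-O control, and it would expose the α-silyloxy centre to proton exchange.
Third would be the aqueous prenylation of the dione (C-, O- and bis-alkylation side by side), followed by five protecting or activating steps that add no skeletal bond.

**Plan of the new route**
Labels: ring A = C1'–C6' (C1' acyl, C2' OH, C3' prenyl, C4' OH); C7 = ketone, C8 = carbinol, C9 = CH2; ring B = catechol.
The retrosynthesis cuts ring A at C1'–C2' and C5'–C6': a Diels–Alder reaction of a 1-methoxy-1,3-bis(silyloxy)diene with a terminal ynone, then loss of methanol.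
This is possible because C2'(O)–C3'(prenyl)–C4'(O)–C5' is the ester carbon, α-carbon, ketone carbon and methyl carbon of a 2-prenylacetoacetate, and C1'(acyl)–C6'(H) are the two carbons of an alkynyl ketone.
Ring B is bought with (R)-danshensu, which also brings C7–C9 and the C8 stereocentre; ring A arises last and is formed directly at the arene oxidation level.
Prenyl is placed by α-alkylation of a β-keto ester; no oxidant and no enolate meet the late material, and no allyl group is put on or taken off.
All five silyl ethers leave in the flask of the key step, so no protected form of the full skeleton is isolated.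

Key step: step 7

Remark: (R)-danshensu is taken as the commercial enantiopure free acid; the commercial sodium salt would be acidified first.

Step 1
Reactants: 1 methyl acetoacetate; 2 prenyl bromide (1-bromo-3-methylbut-2-ene)
Product: 3 methyl 2-acetyl-5-methylhex-4-enoate (racemic)
Conditions: NaH (1.0 equiv), THF, 0 °C; 1 (1.1 equiv), then 2 (1.0 equiv), 0 °C to rt
Reagents that add atoms: none
Why: C-alkylation of the sodium enolate of a β-keto ester by a primary allylic bromide (SN2), with 1 in slight excess to hold back dialkylation; this fixes the prenyl group on the carbon that becomes C3', and the stereocentre of 3 is irrelevant because that carbon becomes sp2.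

Step 2
Reactants: 3 methyl 2-acetyl-5-methylhex-4-enoate
Product: 4 methyl 5-methyl-2-[1-(trimethylsilyloxy)ethylidene]hex-4-enoate (E/Z mixture)
Conditions: Me3SiCl (1.8 equiv), Et3N (1.6 equiv), toluene, rt, 48–72 h; filtration under Ar
Reagents that add atoms: chlorotrimethylsilane, C[Si](C)(C)Cl
Why: Silyl enol ether formation from the enol of the β-keto ester under amine base, the usual first stage for 2-alkylacetoacetates, should give the conjugated β-silyloxy enoate.

Step 3
Reactants: 4 methyl 5-methyl-2-[1-(trimethylsilyloxy)ethylidene]hex-4-enoate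
Product: 6 1-methoxy-2-(3-methylbut-2-en-1-yl)-1,3-bis(trimethylsilyloxy)buta-1,3-diene, via lithium dienolate 5 (not isolated)
Conditions: LiN(iPr)2 (1.3 equiv), THF, −78 °C; Me3SiCl (1.5 equiv), −78 °C to rt; hexane, filtration under Ar, used crude
Reagents that add atoms: chlorotrimethylsilane, C[Si](C)(C)Cl
Why: γ-Deprotonation of the β-silyloxy enoate at the C4 methyl group, the only site that gives an ester dienolate (the prenyl CH2 is cross-conjugated), followed by O-silylation, is the standard second stage of the preparation of 2-alkyl 1-alkoxy-1,3-bis(silyloxy)dienes.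

Step 4
Reactants: 7 (R)-danshensu, (R)-3-(3,4-dihydroxyphenyl)-2-hydroxypropanoic acid
Product: 8 (R)-3-(3,4-dihydroxyphenyl)-2-hydroxy-N-methoxy-N-methylpropanamide
Conditions: MeNHOMe·HCl (1.5 equiv), EDC·HCl (1.3 equiv), HOBt (1.3 equiv), N-methylmorpholine (3 equiv), DMF, 0 °C to rt, Ar
Reagents that add atoms: N,O-dimethylhydroxylamine hydrochloride, CNOC.Cl
Why: Carbodiimide/HOBt amide coupling, in which the amine outcompetes the secondary alcohol and the un-ionised phenols for the active ester, should keep C8 because an α-hydroxy acid has no oxazolone pathway for racemisation.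

Step 5
Reactants: 8 (R)-3-(3,4-dihydroxyphenyl)-2-hydroxy-N-methoxy-N-methylpropanamide
Product: 9 (R)-N-methoxy-N-methyl-2-(triethylsilyloxy)-3-[3,4-bis(triethylsilyloxy)phenyl]propanamide
Conditions: Et3SiCl (3.6 equiv), imidazole (7 equiv), DMF, 0 °C to rt
Reagents that add atoms: chlorotriethylsilane, CC[Si](CC)(CC)Cl
Why: Silyl ether formation at the two phenols and the secondary alcohol with the imidazole-activated silyl chloride does not touch C8, and triethylsilyl is chosen so that these ethers leave together with the trimethylsilyl ethers in step 7.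

Step 6
Reactants: 9 (R)-N-methoxy-N-methyl-2-(triethylsilyloxy)-3-[3,4-bis(triethylsilyloxy)phenyl]propanamide
Product: 11 (R)-4-(triethylsilyloxy)-5-[3,4-bis(triethylsilyloxy)phenyl]pent-1-yn-3-one, via magnesium hemiaminal chelate 10 (not isolated)
Conditions: HC≡CMgBr (2.5 equiv, 0.5 M in THF), THF, −78 to 0 °C; inverse quench into cold 1 M aq. KHSO4/Et2O
Reagents that add atoms: ethynylmagnesium bromide, C#C[Mg]Br
Why: Weinreb ketone synthesis with an alkynyl Grignard reagent, in which the chelated adduct 10 stops over-addition and the weakly basic acetylide does not enolise C8, while the acidic inverse quench protonates the released N,O-dimethylhydroxylamine before it can add to the new ynone.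

Step 7
Reactants: 6 1-methoxy-2-(3-methylbut-2-en-1-yl)-1,3-bis(trimethylsilyloxy)buta-1,3-diene; 11 (R)-4-(triethylsilyloxy)-5-[3,4-bis(triethylsilyloxy)phenyl]pent-1-yn-3-one
Product: 14 (R)-1-[2,4-dihydroxy-3-(3-methylbut-2-en-1-yl)phenyl]-3-(3,4-dihydroxyphenyl)-2-hydroxypropan-1-one (CNP0408242.1), via cycloadduct 12 (not isolated), via aryl bis(trimethylsilyl) ether 13 (not isolated)
Conditions: 6 (1.8 equiv), toluene (1 M), 0 °C to rt, then 45 °C, Ar; then Et3N·3HF (excess), THF/MeCN, 0 °C to rt, Ar, degassed work-up
Reagents that add atoms: none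
Why: Normal-demand Diels–Alder reaction of the doubly donor-activated diene 6 with the terminal ynone 11: the C4 terminus of 6, its most nucleophilic carbon, bonds to the unsubstituted alkyne carbon and the ketene acetal carbon C1 bonds to the acyl-bearing alkyne carbon, giving the cyclohexa-1,4-diene 12, which loses methanol from its C(OMe)(OSiMe3) carbon to give arene 13, and the acidic fluoride then cleaves the two trimethylsilyl and three triethylsilyl ethers. The closest known reaction type is the cycloaddition of 1-alkoxy-1,3-bis(silyloxy)buta-1,3-dienes and 1,1-dialkoxy-3-silyloxybutadienes, 2-alkyl members included, with acetylenic ketones, acetylenic esters and haloquinones, which gives resorcinol derivatives with the acceptor ortho to one oxygen and para to the other. Ring A is closed by an intermolecular (4+2) cycloaddition that forms C1'–C2' and C5'–C6' from two open-chain partners, and it becomes aromatic without an oxidant because the alkyne supplies the missing unsaturation and the ketal carbon carries its own leaving group. No stereocentre is made (the ketal carbon of 12 is a mixture that vanishes on aromatization), and C8 is carried through from (R)-danshensu because the step uses no base and no Lewis acid and the carbinol stays a silyl ether until the buffered desilylation. The step needs regioselectivity and the right sense of aromatization: the first is secured because both oxygenated carbons of 6 polarise the diene the same way and the ynone has a single acceptor, the second because the Si–O bond of the mixed ketal is the one that acid or fluoride breaks, so that this oxygen stays as the C2' hydroxyl and methanol leaves whether desilylation comes before or after the elimination. The prenyl group was already fixed at C3' in step 1, so no regiochemical prenylation of a resorcinol arises.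

**Compound list**
1 | methyl acetoacetate | COC(=O)CC(C)=O | starting material
2 | prenyl bromide (1-bromo-3-methylbut-2-ene) | CC(C)=CCBr | starting material
3 | methyl 2-acetyl-5-methylhex-4-enoate (racemic) | COC(=O)C(CC=C(C)C)C(C)=O | intermediate
4 | methyl 5-methyl-2-[1-(trimethylsilyloxy)ethylidene]hex-4-enoate (E/Z mixture) | COC(=O)C(CC=C(C)C)=C(C)O[Si](C)(C)C | intermediate
5 | lithium 1-methoxy-2-(3-methylbut-2-en-1-yl)-3-(trimethylsilyloxy)buta-1,3-dien-1-olate (not isolated) | COC(O[Li])=C(CC=C(C)C)C(=C)O[Si](C)(C)C | intermediate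
6 | 1-methoxy-2-(3-methylbut-2-en-1-yl)-1,3-bis(trimethylsilyloxy)buta-1,3-diene (C1=C2 geometry unspecified) | COC(O[Si](C)(C)C)=C(CC=C(C)C)C(=C)O[Si](C)(C)C | intermediate
7 | (R)-danshensu, (R)-3-(3,4-dihydroxyphenyl)-2-hydroxypropanoic acid | OC(=O)[C@H](O)Cc1ccc(O)c(O)c1 | starting material
8 | (R)-3-(3,4-dihydroxyphenyl)-2-hydroxy-N-methoxy-N-methylpropanamide | CON(C)C(=O)[C@H](O)Cc1ccc(O)c(O)c1 | intermediate
9 | (R)-N-methoxy-N-methyl-2-(triethylsilyloxy)-3-[3,4-bis(triethylsilyloxy)phenyl]propanamide | CON(C)C(=O)[C@H](O[Si](CC)(CC)CC)Cc1ccc(O[Si](CC)(CC)CC)c(O[Si](CC)(CC)CC)c1 | intermediate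
10 | bromomagnesium (4R)-3-[methoxy(methyl)amino]-4-(triethylsilyloxy)-5-[3,4-bis(triethylsilyloxy)phenyl]pent-1-yn-3-olate (chelated adduct, not isolated; C3 unspecified) | C#CC(O[Mg]Br)(N(C)OC)[C@H](O[Si](CC)(CC)CC)Cc1ccc(O[Si](CC)(CC)CC)c(O[Si](CC)(CC)CC)c1 | intermediate
11 | (R)-4-(triethylsilyloxy)-5-[3,4-bis(triethylsilyloxy)phenyl]pent-1-yn-3-one | C#CC(=O)[C@H](O[Si](CC)(CC)CC)Cc1ccc(O[Si](CC)(CC)CC)c(O[Si](CC)(CC)CC)c1 | intermediate
12 | (2R)-1-[6-methoxy-5-(3-methylbut-2-en-1-yl)-4,6-bis(trimethylsilyloxy)cyclohexa-1,4-dien-1-yl]-2-(triethylsilyloxy)-3-[3,4-bis(triethylsilyloxy)phenyl]propan-1-one (cycloadduct, not isolated; ring C6 unspecified) | COC1(O[Si](C)(C)C)C(CC=C(C)C)=C(O[Si](C)(C)C)CC=C1C(=O)[C@H](O[Si](CC)(CC)CC)Cc1ccc(O[Si](CC)(CC)CC)c(O[Si](CC)(CC)CC)c1 | intermediate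
13 | (R)-1-[3-(3-methylbut-2-en-1-yl)-2,4-bis(trimethylsilyloxy)phenyl]-2-(triethylsilyloxy)-3-[3,4-bis(triethylsilyloxy)phenyl]propan-1-one (not isolated) | CC(C)=CCc1c(O[Si](C)(C)C)ccc(C(=O)[C@H](O[Si](CC)(CC)CC)Cc2ccc(O[Si](CC)(CC)CC)c(O[Si](CC)(CC)CC)c2)c1O[Si](C)(C)C | intermediate
14 | (R)-1-[2,4-dihydroxy-3-(3-methylbut-2-en-1-yl)phenyl]-3-(3,4-dihydroxyphenyl)-2-hydroxypropan-1-one (CNP0408242.1) | CC(C)=CCc1c(O)ccc(C(=O)[C@H](O)Cc2ccc(O)c(O)c2)c1O | target

**Step count**
Total: 7 steps. Longest linear sequence: 4 steps (steps 1, 2, 3, 7 or steps 4, 5, 6, 7).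

**Steps most likely to fail**

Step 7. The cycloaddition of the tetrasubstituted diene may be slow, so that the diene is lost to hydrolysis or to an open-chain Michael adduct formed by silyl transfer. Aromatization may also proceed with loss of silanol in place of methanol, leaving a C2' methyl ether. The fallback sets out from 9 and comes back at 14, and takes ring A as a preformed arene. 1,3-Bis(methoxymethoxy)benzene F1 would be lithiated between the two acetal oxygens (n-BuLi, THF, 0 °C) and prenylated with 2 (CuI, 10 mol %) to 1,3-bis(methoxymethoxy)-2-(3-methylbut-2-en-1-yl)benzene F2. A second directed ortho-lithiation (n-BuLi, TMEDA, THF, 0 °C) and addition of the aryllithium to 9 at −78 °C would give (R)-1-[2,4-bis(methoxymethoxy)-3-(3-methylbut-2-en-1-yl)phenyl]-2-(triethylsilyloxy)-3-[3,4-bis(triethylsilyloxy)phenyl]propan-1-one F3. Methanolic HCl at or below 40 °C would then remove the two methoxymethyl and three triethylsilyl groups to give 14.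

Step 6. The released N,O-dimethylhydroxylamine may add to the terminal ynone during the quench, or the Grignard reagent may strip aryl silyl groups. The fallback sets out from 9 and comes back at 11. Reduction of 9 with iBu2AlH (THF, −78 °C) would give (R)-2-(triethylsilyloxy)-3-[3,4-bis(triethylsilyloxy)phenyl]propanal F4. Addition of HC≡CMgBr at −78 °C would give (4R)-4-(triethylsilyloxy)-5-[3,4-bis(triethylsilyloxy)phenyl]pent-1-yn-3-ol F5 as a mixture at the new carbinol. Oxidation with Dess–Martin periodinane (NaHCO3, CH2Cl2, 0 °C) would give 11; the hydroxylamine is washed out before any ynone exists.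

Step 4. The unprotected hydroxy acid may esterify with itself to oligomers, or the free catechol may oxidise under the coupling conditions. The fallback sets out from 7 and comes back at 9. Fischer esterification (MeOH, cat. H2SO4, reflux, Ar) would give methyl (R)-3-(3,4-dihydroxyphenyl)-2-hydroxypropanoate F6. Silylation (Et3SiCl, imidazole, DMF) would give methyl (R)-2-(triethylsilyloxy)-3-[3,4-bis(triethylsilyloxy)phenyl]propanoate F7. Aminolysis with MeNHOMe·HCl and iPrMgCl (THF, −20 to 0 °C) would give 9.

**Further compounds**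
F1 | step 7 | 1,3-bis(methoxymethoxy)benzene | COCOc1cccc(OCOC)c1
F2 | step 7 | 1,3-bis(methoxymethoxy)-2-(3-methylbut-2-en-1-yl)benzene | COCOc1cccc(OCOC)c1CC=C(C)C
F3 | step 7 | (R)-1-[2,4-bis(methoxymethoxy)-3-(3-methylbut-2-en-1-yl)phenyl]-2-(triethylsilyloxy)-3-[3,4-bis(triethylsilyloxy)phenyl]propan-1-one | COCOc1ccc(C(=O)[C@H](O[Si](CC)(CC)CC)Cc2ccc(O[Si](CC)(CC)CC)c(O[Si](CC)(CC)CC)c2)c(OCOC)c1CC=C(C)C
F4 | step 6 | (R)-2-(triethylsilyloxy)-3-[3,4-bis(triethylsilyloxy)phenyl]propanal | O=C[C@H](O[Si](CC)(CC)CC)Cc1ccc(O[Si](CC)(CC)CC)c(O[Si](CC)(CC)CC)c1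
F5 | step 6 | (4R)-4-(triethylsilyloxy)-5-[3,4-bis(triethylsilyloxy)phenyl]pent-1-yn-3-ol (C3 unspecified) | C#CC(O)[C@H](O[Si](CC)(CC)CC)Cc1ccc(O[Si](CC)(CC)CC)c(O[Si](CC)(CC)CC)c1
F6 | step 4 | methyl (R)-3-(3,4-dihydroxyphenyl)-2-hydroxypropanoate | COC(=O)[C@H](O)Cc1ccc(O)c(O)c1
F7 | step 4 | methyl (R)-2-(triethylsilyloxy)-3-[3,4-bis(triethylsilyloxy)phenyl]propanoate | COC(=O)[C@H](O[Si](CC)(CC)CC)Cc1ccc(O[Si](CC)(CC)CC)c(O[Si](CC)(CC)CC)c1
A1 | direct plan | cyclohexane-1,3-dione | O=C1CCCC(=O)C1
A2 | direct plan | 2-(3-methylbut-2-en-1-yl)cyclohexane-1,3-dione | CC(C)=CCC1C(=O)CCCC1=O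
A3 | direct plan | 3-(allyloxy)-2-(3-methylbut-2-en-1-yl)cyclohex-2-en-1-one | C=CCOC1=C(CC=C(C)C)C(=O)CCC1
A4 | direct plan | (R)-2-(tert-butyldimethylsilyloxy)-3-[3,4-bis(tert-butyldimethylsilyloxy)phenyl]-N-methoxy-N-methylpropanamide | CON(C)C(=O)[C@H](O[Si](C)(C)C(C)(C)C)Cc1ccc(O[Si](C)(C)C(C)(C)C)c(O[Si](C)(C)C(C)(C)C)c1
A5 | direct plan | 3-(allyloxy)-6-{(2R)-2-(tert-butyldimethylsilyloxy)-3-[3,4-bis(tert-butyldimethylsilyloxy)phenyl]propanoyl}-2-(3-methylbut-2-en-1-yl)cyclohex-2-en-1-one | C=CCOC1=C(CC=C(C)C)C(=O)C(CC1)C(=O)[C@H](O[Si](C)(C)C(C)(C)C)Cc1ccc(O[Si](C)(C)C(C)(C)C)c(O[Si](C)(C)C(C)(C)C)c1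
A6 | direct plan | (R)-1-[4-(allyloxy)-2-hydroxy-3-(3-methylbut-2-en-1-yl)phenyl]-2-(tert-butyldimethylsilyloxy)-3-[3,4-bis(tert-butyldimethylsilyloxy)phenyl]propan-1-one | C=CCOc1ccc(C(=O)[C@H](O[Si](C)(C)C(C)(C)C)Cc2ccc(O[Si](C)(C)C(C)(C)C)c(O[Si](C)(C)C(C)(C)C)c2)c(O)c1CC=C(C)C
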